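**Plan** (germacranolide numbering: C1 ketone, C2=C3 furanone enol ether, C4=C5 alkene bearing C15, C6 lactone carbinol, C7, C8 ester carbinol, C9, quaternary C10 with C14, C11=C13 methylene, C12 lactone carbonyl)
Retrosynthesis: the furanone ring (O, C10, C1, C2, C3) is an α'-hydroxy ynone in disguise, so O–C3 is cut first, then C1–C2 of the ten-membered carbocycle (C1 aldehyde on quaternary C10, C2 iodoalkyne held cis to C6 by the C4=C5 alkene); further cuts are C3–C4 (Sonogashira), the C8–O ester bond (with inversion), C7–C8 (Barbier) and C7=C11 of a butenolide (metathesis).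
Forward: the butenolide ring is made first; the zinc Barbier coupling joins the C6–C15 and C8–C1 halves and converts the butenolide into the α-methylene lactone; the ten-membered ring follows by chromium-mediated alkynyl addition; the furanone ring closes last by gold-catalysed 5-endo-dig attack of the C10 hydroxyl on C3.
Stereochemistry: C10 from (R)-2-methylglycidol; C6 from a lipase resolution; C7 by attack anti to the C6 substituent; C8 from the chair Barbier transition state followed by Mitsunobu inversion; the ester stereocentre from (R)-2-methylbutanoic acid; the C4=C5 geometry from hydroxyl-directed trans-hydroalumination/iodination.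

Key step: step 15

Assumption (chemistry): the zinc Barbier addition is taken to follow the closed chair transition state and give the C8 (S) carbinol, which is why the ester is then introduced with inversion.

Step 1
Reactants: 1 (R)-2-methylglycidol; 2 vinylmagnesium bromide
Product: 3 (2S)-2-methylpent-4-ene-1,2-diol
Conditions: CH2=CHMgBr (2.5 equiv), CuI (10 mol %), THF, −30 → 0 °C
Reagents that add atoms: none
Why: Copper-catalysed Grignard opening of the 2,2-disubstituted epoxide occurs at the unhindered CH2 terminus (the first equivalent only deprotonates the hydroxyl), so the C10 carbinol centre of 1 is carried over unchanged.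

Step 2
Reactants: 3 (2S)-2-methylpent-4-ene-1,2-diol
Product: 4 (4S)-4-methyl-4,5-bis(triethylsilyloxy)pent-1-ene
Conditions: Et3SiOTf (2.4 equiv), 2,6-lutidine, CH2Cl2, −78 → 0 °C
Reagents that add atoms: triethylsilyl trifluoromethanesulfonate, CC[Si](CC)(CC)OS(=O)(=O)C(F)(F)F
Why: Silyl ether formation with the silyl triflate and a hindered pyridine base caps both the primary and the tertiary hydroxyl without touching the stereocentre.

Step 3
Reactants: 4 (4S)-4-methyl-4,5-bis(triethylsilyloxy)pent-1-ene
Product: 6 (3S)-3-methyl-3,4-bis(triethylsilyloxy)butanal, via ozonide 5 (not isolated)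
Conditions: O3, CH2Cl2, −78 °C; then PPh3, −78 °C → rt
Reagents that add atoms: ozone, O=[O+][O-]
Why: Ozonolysis with reductive phosphine work-up cleaves the only alkene to the C8 aldehyde, silyl ethers being inert to ozone at low temperature.

Step 4
Reactants: 7 propargyl alcohol
Product: 8 tert-butyl(diphenyl)(prop-2-yn-1-yloxy)silane
Conditions: t-BuPh2SiCl, imidazole, CH2Cl2, 0 °C → rt
Reagents that add atoms: tert-butyl(chloro)diphenylsilane, CC(C)(C)[Si](Cl)(c1ccccc1)c1ccccc1
Why: Imidazole-promoted silylation of a primary alcohol; the bulky silyl group is chosen because it must outlast two later triethylsilyl cleavages.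

Step 5
Reactants: 8 tert-butyl(diphenyl)(prop-2-yn-1-yloxy)silane; 9 acrolein
Product: 11 rac-6-(tert-butyldiphenylsilyloxy)hex-1-en-4-yn-3-ol, via lithium acetylide 10 (not isolated)
Conditions: n-BuLi, THF, −78 °C; then acrolein, −78 °C
Reagents that add atoms: none
Why: Deprotonation of the terminal alkyne and 1,2-addition of the lithium acetylide to the enal at low temperature gives the racemic C6 carbinol.

Step 6
Reactants: 11 rac-6-(tert-butyldiphenylsilyloxy)hex-1-en-4-yn-3-ol
Product: 12 (3S)-6-(tert-butyldiphenylsilyloxy)hex-1-en-4-yn-3-ol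
Conditions: Burkholderia cepacia lipase (lipase PS), vinyl acetate, hexane, 30 °C, stopped just beyond half conversion
Reagents that add atoms: none
Why: Lipase-catalysed kinetic resolution by transesterification: by the empirical size rule for secondary alcohols the enzyme should acetylate the 3R enantiomer (long alkynyl arm as large group, vinyl as medium group) and leave the 3S alcohol that becomes C6.

Step 7
Reactants: 12 (3S)-6-(tert-butyldiphenylsilyloxy)hex-1-en-4-yn-3-ol
Product: 14 (3S,4Z)-6-(tert-butyldiphenylsilyloxy)-5-iodohexa-1,4-dien-3-ol, via sodium alkenylalanate 13 (not isolated)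
Conditions: NaAlH2(OCH2CH2OMe)2, THF, 0 °C; then N-iodosuccinimide, −78 °C
Reagents that add atoms: N-iodosuccinimide, O=C1CCC(=O)N1I
Why: Hydroxyl-directed trans-hydroalumination of the propargylic alcohol delivers hydride to C5 and aluminium to C4 within a five-membered alanate, and iodinolysis with retention gives the iodoalkene with C6 cis to iodine, the geometry the ring later needs.

Step 8
Reactants: 14 (3S,4Z)-6-(tert-butyldiphenylsilyloxy)-5-iodohexa-1,4-dien-3-ol; 15 2-(bromomethyl)acrylic acid
Product: 16 (3S,4Z)-6-(tert-butyldiphenylsilyloxy)-5-iodohexa-1,4-dien-3-yl 2-(bromomethyl)prop-2-enoate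
Conditions: DCC, DMAP (5 mol %), CH2Cl2, 0 °C
Reagents that add atoms: none
Why: Steglich esterification acylates the secondary alcohol with retention at C6; DMAP is kept catalytic and the temperature low so that the allylic bromide is not quaternised.

Step 9
Reactants: 16 (3S,4Z)-6-(tert-butyldiphenylsilyloxy)-5-iodohexa-1,4-dien-3-yl 2-(bromomethyl)prop-2-enoate
Product: 17 (5S)-3-(bromomethyl)-5-[(1Z)-3-(tert-butyldiphenylsilyloxy)-2-iodoprop-1-en-1-yl]furan-2(5H)-one
Conditions: second-generation Grubbs catalyst (H2IMes)(PCy3)Cl2Ru=CHPh (5 mol %), CH2Cl2 (0.01 M), 40 °C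
Reagents that add atoms: none
Why: Ring-closing metathesis between the terminal vinyl group and the acrylate closes the five-membered butenolide with loss of ethene, while the trisubstituted iodoalkene is too hindered to take part and C6 is untouched.

Step 10
Reactants: 17 (5S)-3-(bromomethyl)-5-[(1Z)-3-(tert-butyldiphenylsilyloxy)-2-iodoprop-1-en-1-yl]furan-2(5H)-one; 6 (3S)-3-methyl-3,4-bis(triethylsilyloxy)butanal
Product: 19 (4R,5S)-4-[(1S,3S)-1-hydroxy-3-methyl-3,4-bis(triethylsilyloxy)butyl]-5-[(1Z)-3-(tert-butyldiphenylsilyloxy)-2-iodoprop-1-en-1-yl]-3-methylideneoxolan-2-one, via allylzinc bromide 18 (not isolated)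
Conditions: Zn dust, THF/sat. aq NH4Cl, 0 °C → rt
Reagents that add atoms: none
Why: Barbier allylation: the allylzinc formed in situ adds through its γ-carbon C7 to aldehyde 6 and restores the exocyclic methylene; the aldehyde should approach anti to the C6 alkenyl group (6,7-trans lactone) and, the ring locking the allylzinc in an (E)-type geometry, a closed chair transition state with the aldehyde residue equatorial should give the anti carbinol, C8 (S).

Step 11
Reactants: 19 the C8 (S) carbinol of step 10; 20 (R)-2-methylbutanoic acid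
Product: 21 (1R,3S)-1-[(2S,3R)-2-[(1Z)-3-(tert-butyldiphenylsilyloxy)-2-iodoprop-1-en-1-yl]-4-methylidene-5-oxooxolan-3-yl]-3-methyl-3,4-bis(triethylsilyloxy)butyl (2R)-2-methylbutanoate
Conditions: PPh3, DIAD (betaine preformed), toluene, 0 °C → rt
Reagents that add atoms: none
Why: Mitsunobu esterification: the C8 oxyphosphonium is displaced by the carboxylate with inversion, so the side chain is attached and C8 is turned into the required R configuration in one operation, the neutral conditions leaving the α-stereocentre of the acid intact.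

Step 12
Reactants: 21 the iodoalkene ester of step 11; 22 trimethylsilylacetylene
Product: 23 (1R,3S)-1-[(2R,3R)-2-[(1E)-2-[(tert-butyldiphenylsilyloxy)methyl]-4-(trimethylsilyl)but-1-en-3-yn-1-yl]-4-methylidene-5-oxooxolan-3-yl]-3-methyl-3,4-bis(triethylsilyloxy)butyl (2R)-2-methylbutanoate
Conditions: PdCl2(PPh3)2 (5 mol %), CuI (10 mol %), Et3N, THF, rt
Reagents that add atoms: none
Why: Sonogashira coupling of the alkenyl iodide proceeds with retention of alkene geometry (C6 stays cis to the new alkyne; the descriptor becomes E only through a priority change), and a tertiary amine is used so that no amine adds to the methylene lactone.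

Step 13
Reactants: 23 the silylated enyne of step 12
Product: 24 (1R,3S)-1-[(2R,3R)-2-[(1E)-2-[(tert-butyldiphenylsilyloxy)methyl]-4-iodobut-1-en-3-yn-1-yl]-4-methylidene-5-oxooxolan-3-yl]-3-methyl-3,4-bis(triethylsilyloxy)butyl (2R)-2-methylbutanoate
Conditions: N-iodosuccinimide, AgNO3 (10 mol %), DMF, rt, dark
Reagents that add atoms: N-iodosuccinimide, O=C1CCC(=O)N1I
Why: Silver-catalysed iododesilylation of the alkynylsilane gives the 1-iodoalkyne under neutral conditions that spare the esters and silyl ethers.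

Step 14
Reactants: 24 the iodoalkyne of step 13
Product: 25 (1R,3S)-1-[(2R,3R)-2-[(1E)-2-[(tert-butyldiphenylsilyloxy)methyl]-4-iodobut-1-en-3-yn-1-yl]-4-methylidene-5-oxooxolan-3-yl]-3-methyl-4-oxo-3-(triethylsilyloxy)butyl (2R)-2-methylbutanoate
Conditions: (COCl)2, DMSO, CH2Cl2, −78 → −40 °C; then Et3N, −78 → 0 °C
Reagents that add atoms: none
Why: Swern oxidation applied directly to the silyl ether: activated DMSO cleaves and oxidises primary triethylsilyl ethers while the tertiary triethylsilyl and the tert-butyldiphenylsilyl ethers are inert, and the resulting aldehyde has no α-hydrogen to epimerise.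

Step 15
Reactants: 25 the iodoalkyne aldehyde of step 14
Product: 27 ten-membered cyclic enyne carbinol (C1 epimers), via alkynylchromium dichloride 26 (not isolated)
Conditions: CrCl2 (10 equiv), NiCl2 (1 mol % of the CrCl2), THF, rt, syringe-pump addition to 0.002 M
Reagents that add atoms: none
Why: Zerovalent nickel, formed from NiCl2 by CrCl2, inserts into the C2–I bond and transmetalation to trivalent chromium gives alkynylchromium 26, which adds to the C1 aldehyde. The closest known reaction type is the chromium/nickel-mediated (Nozaki–Hiyama–Kishi) cyclisation of iodoalkyne aldehydes to nine- and ten-membered cyclic enynes and enediynes. The one ring formed, the ten-membered carbocycle C1–C10, closes in a 10-exo-trig mode. The new C1 carbinol centre is not controlled and need not be, since both epimers are oxidised to the same ketone in step 16. The step needs chemoselectivity for the aldehyde and ring closure over oligomerisation: alkynylchromium reagents do not attack lactones, esters or enoates, and high dilution together with the cis C4=C5 alkene and the quaternary C10 hold the two termini close. With one alkyne and four sp3 carbons the ring is less strained than the cyclic enediynes closed in this way.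

Step 16
Reactants: 27 ten-membered cyclic enyne carbinol (C1 epimers)
Product: 28 ten-membered cyclic ynone (1-oxo compound)
Conditions: Dess–Martin periodinane, NaHCO3, CH2Cl2, 0 °C → rt
Reagents that add atoms: none
Why: Dess–Martin oxidation converts both propargylic C1 epimers into the same conjugated ynone under buffered conditions that leave the silyl ethers and the methylene lactone alone.

Step 17
Reactants: 28 ten-membered cyclic ynone
Product: 29 10-hydroxy ynone
Conditions: HF·pyridine, pyridine, THF, 0 °C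
Reagents that add atoms: none
Why: Fluoride-mediated desilylation: buffered HF·pyridine at 0 °C removes the triethylsilyl group from the tertiary C10 oxygen, whereas the bulkier tert-butyldiphenylsilyl ether at C15 is much slower and is kept to block the allylic hydroxyl during the next step.

Step 18
Reactants: 29 10-hydroxy ynone
Product: 30 15-O-tert-butyldiphenylsilyl ether of the target
Conditions: Ph3PAuNTf2 (5 mol %), toluene, rt
Reagents that add atoms: none
Why: Gold-catalysed 5-endo-dig cycloisomerisation of the α'-hydroxy ynone: the cationic monovalent gold complex activates C2≡C3, the C10 hydroxyl attacks C3 (the β-carbon of the ynone) and protodeauration gives the 3(2H)-furanone and the oxygen bridge, releasing alkyne strain and creating no new stereocentre.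

Step 19
Reactants: 30 15-O-tert-butyldiphenylsilyl ether of the target
Product: 31 target CNP0307052.2
Conditions: Bu4NF, AcOH (1:1), THF, 0 °C → rt
Reagents that add atoms: none
Why: Acetic acid-buffered fluoride desilylation frees the C15 hydroxyl without exposing the methylene lactone, the ester or the furanone to basic fluoride.

**Compound list**

1 | (R)-2-methylglycidol, (2R)-(2-methyloxiran-2-yl)methanol | OC[C@]1(C)CO1 | starting material
2 | vinylmagnesium bromide | C=C[Mg]Br | starting material
3 | (2S)-2-methylpent-4-ene-1,2-diol | C=CC[C@](C)(O)CO | intermediate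
4 | (4S)-4-methyl-4,5-bis(triethylsilyloxy)pent-1-ene | C=CC[C@](C)(O[Si](CC)(CC)CC)CO[Si](CC)(CC)CC | intermediate
5 | ozonide of 4, 3-[(2S)-2-methyl-2,3-bis(triethylsilyloxy)propyl]-1,2,4-trioxolane (epimers at the ring carbon) | O1OC(C[C@](C)(O[Si](CC)(CC)CC)CO[Si](CC)(CC)CC)OC1 | intermediate
6 | (3S)-3-methyl-3,4-bis(triethylsilyloxy)butanal | O=CC[C@](C)(O[Si](CC)(CC)CC)CO[Si](CC)(CC)CC | intermediate
7 | propargyl alcohol | C#CCO | starting material
8 | tert-butyl(diphenyl)(prop-2-yn-1-yloxy)silane | C#CCO[Si](c1ccccc1)(c1ccccc1)C(C)(C)C | intermediate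
9 | acrolein | C=CC=O | starting material
10 | lithium acetylide of 8 | [Li]C#CCO[Si](c1ccccc1)(c1ccccc1)C(C)(C)C | intermediate
11 | rac-6-(tert-butyldiphenylsilyloxy)hex-1-en-4-yn-3-ol | C=CC(O)C#CCO[Si](c1ccccc1)(c1ccccc1)C(C)(C)C | intermediate
12 | (3S)-6-(tert-butyldiphenylsilyloxy)hex-1-en-4-yn-3-ol | C=C[C@@H](C#CCO[Si](c1ccccc1)(c1ccccc1)C(C)(C)C)O | intermediate
13 | sodium alkenylalanate from 12 (five-membered O–Al–C4=C5–C6 ring, C6 S, two 2-methoxyethoxy groups on aluminium) | [Na+].C=C[C@H]1C=C(CO[Si](c2ccccc2)(c2ccccc2)C(C)(C)C)[Al-](OCCOC)(OCCOC)O1 | intermediate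
14 | (3S,4Z)-6-(tert-butyldiphenylsilyloxy)-5-iodohexa-1,4-dien-3-ol | C=C[C@@H](/C=C(/CO[Si](c1ccccc1)(c1ccccc1)C(C)(C)C)I)O | intermediate
15 | 2-(bromomethyl)acrylic acid | C=C(CBr)C(=O)O | starting material
16 | (3S,4Z)-6-(tert-butyldiphenylsilyloxy)-5-iodohexa-1,4-dien-3-yl 2-(bromomethyl)prop-2-enoate | C=C[C@@H](/C=C(/CO[Si](c1ccccc1)(c1ccccc1)C(C)(C)C)I)OC(=O)C(=C)CBr | intermediate
17 | (5S)-3-(bromomethyl)-5-[(1Z)-3-(tert-butyldiphenylsilyloxy)-2-iodoprop-1-en-1-yl]furan-2(5H)-one | BrCC1=C[C@@H](/C=C(/CO[Si](c2ccccc2)(c2ccccc2)C(C)(C)C)I)OC1=O | intermediate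
18 | allylzinc bromide from 17 | Br[Zn]CC1=C[C@@H](/C=C(/CO[Si](c2ccccc2)(c2ccccc2)C(C)(C)C)I)OC1=O | intermediate
19 | (4R,5S)-4-[(1S,3S)-1-hydroxy-3-methyl-3,4-bis(triethylsilyloxy)butyl]-5-[(1Z)-3-(tert-butyldiphenylsilyloxy)-2-iodoprop-1-en-1-yl]-3-methylideneoxolan-2-one | C=C1C(=O)O[C@H](/C=C(/CO[Si](c2ccccc2)(c2ccccc2)C(C)(C)C)I)[C@H]1[C@@H](O)C[C@](C)(O[Si](CC)(CC)CC)CO[Si](CC)(CC)CC | intermediate
20 | (R)-2-methylbutanoic acid | OC(=O)[C@H](C)CC | starting material
21 | (1R,3S)-1-[(2S,3R)-2-[(1Z)-3-(tert-butyldiphenylsilyloxy)-2-iodoprop-1-en-1-yl]-4-methylidene-5-oxooxolan-3-yl]-3-methyl-3,4-bis(triethylsilyloxy)butyl (2R)-2-methylbutanoate | C=C1C(=O)O[C@H](/C=C(/CO[Si](c2ccccc2)(c2ccccc2)C(C)(C)C)I)[C@H]1[C@H](OC(=O)[C@H](C)CC)C[C@](C)(O[Si](CC)(CC)CC)CO[Si](CC)(CC)CC | intermediate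
22 | trimethylsilylacetylene | C#C[Si](C)(C)C | starting material
23 | (1R,3S)-1-[(2R,3R)-2-[(1E)-2-[(tert-butyldiphenylsilyloxy)methyl]-4-(trimethylsilyl)but-1-en-3-yn-1-yl]-4-methylidene-5-oxooxolan-3-yl]-3-methyl-3,4-bis(triethylsilyloxy)butyl (2R)-2-methylbutanoate | C=C1C(=O)O[C@H](/C=C(/CO[Si](c2ccccc2)(c2ccccc2)C(C)(C)C)C#C[Si](C)(C)C)[C@H]1[C@H](OC(=O)[C@H](C)CC)C[C@](C)(O[Si](CC)(CC)CC)CO[Si](CC)(CC)CC | intermediate
24 | (1R,3S)-1-[(2R,3R)-2-[(1E)-2-[(tert-butyldiphenylsilyloxy)methyl]-4-iodobut-1-en-3-yn-1-yl]-4-methylidene-5-oxooxolan-3-yl]-3-methyl-3,4-bis(triethylsilyloxy)butyl (2R)-2-methylbutanoate | C=C1C(=O)O[C@H](/C=C(/CO[Si](c2ccccc2)(c2ccccc2)C(C)(C)C)C#CI)[C@H]1[C@H](OC(=O)[C@H](C)CC)C[C@](C)(O[Si](CC)(CC)CC)CO[Si](CC)(CC)CC | intermediate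
25 | (1R,3S)-1-[(2R,3R)-2-[(1E)-2-[(tert-butyldiphenylsilyloxy)methyl]-4-iodobut-1-en-3-yn-1-yl]-4-methylidene-5-oxooxolan-3-yl]-3-methyl-4-oxo-3-(triethylsilyloxy)butyl (2R)-2-methylbutanoate (key-step precursor) | C=C1C(=O)O[C@H](/C=C(/CO[Si](c2ccccc2)(c2ccccc2)C(C)(C)C)C#CI)[C@H]1[C@H](OC(=O)[C@H](C)CC)C[C@](C)(O[Si](CC)(CC)CC)C=O | intermediate
26 | alkynylchromium dichloride from 25 | C=C1C(=O)O[C@H](/C=C(/CO[Si](c2ccccc2)(c2ccccc2)C(C)(C)C)C#C[Cr](Cl)Cl)[C@H]1[C@H](OC(=O)[C@H](C)CC)C[C@](C)(O[Si](CC)(CC)CC)C=O | intermediate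
27 | ten-membered cyclic enyne carbinol: 1-hydroxy, C2≡C3, C4=C5 with C6 cis to C3, 6,12-olide with 11(13)-methylene, 8-O-(2R)-2-methylbutanoyl, 10-O-triethylsilyl, 15-O-tert-butyldiphenylsilyl; 6R,7R,8R,10S, C1 epimers (key-step product) | C=C1C(=O)O[C@@H]2/C=C(/CO[Si](c3ccccc3)(c3ccccc3)C(C)(C)C)C#CC(O)[C@](C)(C[C@@H](OC(=O)[C@H](C)CC)[C@@H]12)O[Si](CC)(CC)CC | intermediate
28 | ten-membered cyclic ynone: the 1-oxo compound corresponding to 27; 6R,7R,8R,10S | C=C1C(=O)O[C@@H]2/C=C(/CO[Si](c3ccccc3)(c3ccccc3)C(C)(C)C)C#CC(=O)[C@](C)(C[C@@H](OC(=O)[C@H](C)CC)[C@@H]12)O[Si](CC)(CC)CC | intermediate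
29 | 10-hydroxy ynone: 28 without the triethylsilyl group; 6R,7R,8R,10S | C=C1C(=O)O[C@@H]2/C=C(/CO[Si](c3ccccc3)(c3ccccc3)C(C)(C)C)C#CC(=O)[C@](C)(C[C@@H](OC(=O)[C@H](C)CC)[C@@H]12)O | intermediate
30 | 15-O-tert-butyldiphenylsilyl ether of the target (furanone closed, 4Z); 6R,7R,8R,10S | C=C1C(=O)O[C@@H]2/C=C(/CO[Si](c4ccccc4)(c4ccccc4)C(C)(C)C)C3=CC(=O)[C@](C)(C[C@@H](OC(=O)[C@H](C)CC)[C@@H]12)O3 | intermediate
31 | CNP0307052.2 | C=C1C(=O)O[C@@H]2/C=C(/CO)C3=CC(=O)[C@](C)(C[C@@H](OC(=O)[C@H](C)CC)[C@@H]12)O3 | target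

**Step count**

Total: 19 steps. Longest linear sequence: 16 steps (steps 4–19, from propargyl alcohol); the aldehyde branch (steps 1–3) joins at step 10.

**Steps most likely to fail**

Step 15 (ring closure). Oligomerisation or simple reduction of the alkynyl iodide may outrun the 10-exo-trig addition. The fallback closes the same ring at C3–C4 instead and sets out from 21. Direct Swern oxidation of its primary triethylsilyl ether (conditions of step 14) gives the iodoalkene aldehyde F1. Addition of HC≡CMgBr in THF at −78 °C, where the aldehyde reacts well before the lactone or ester, gives the ethynyl carbinol F2 as C1 epimers. An intramolecular Sonogashira coupling (PdCl2(PPh3)2, CuI, Et3N, THF, slow addition at high dilution) then joins C3 to C4 and returns to the route at 27.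

Step 11 (Mitsunobu inversion). The hindered C8 oxyphosphonium may eliminate toward a C7=C8 diene or be acylated with retention. The fallback replaces it by a two-step sulfonate displacement starting from 19. ClCH2SO2Cl in pyridine at 0 °C gives the chloromethanesulfonate F3. Displacement with the caesium salt of 20 (Cs2CO3, 18-crown-6, toluene, 60 °C) proceeds with inversion and rejoins the route at 21.

Step 10 (Barbier coupling). Simple diastereoselection may not follow the chair model (open or boat transition state) and may deliver mainly the C8 epimer. In that case the coupling of 17 with 6 gives the C8 (R) carbinol F4, which already has the configuration of the target. It is esterified with retention by 20 under Steglich conditions (DCC, DMAP, CH2Cl2, 0 °C), which returns to the route at 21 and makes the inversion unnecessary.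

**Further compounds**

F1 | step 15 | C1 aldehyde of iodoalkene ester 21 (primary silyl ether oxidised) | C=C1C(=O)O[C@H](/C=C(/CO[Si](c2ccccc2)(c2ccccc2)C(C)(C)C)I)[C@H]1[C@H](OC(=O)[C@H](C)CC)C[C@](C)(O[Si](CC)(CC)CC)C=O
F2 | step 15 | 1-ethynyl carbinol from F1 (C1 epimers) | C=C1C(=O)O[C@H](/C=C(/CO[Si](c2ccccc2)(c2ccccc2)C(C)(C)C)I)[C@H]1[C@H](OC(=O)[C@H](C)CC)C[C@](C)(O[Si](CC)(CC)CC)C(O)C#C
F3 | step 11 | C8 (S) chloromethanesulfonate of 19 | C=C1C(=O)O[C@H](/C=C(/CO[Si](c2ccccc2)(c2ccccc2)C(C)(C)C)I)[C@H]1[C@@H](OS(=O)(=O)CCl)C[C@](C)(O[Si](CC)(CC)CC)CO[Si](CC)(CC)CC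
F4 | step 10 | C8 (R) epimer of carbinol 19 | C=C1C(=O)O[C@H](/C=C(/CO[Si](c2ccccc2)(c2ccccc2)C(C)(C)C)I)[C@H]1[C@H](O)C[C@](C)(O[Si](CC)(CC)CC)CO[Si](CC)(CC)CC
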